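Product forms one for one from reagent, and the 0.40 M of starting material stands above the 0.380 M of reagent. So reagent is the limiting reagent, and product can reach 95.0 % of the starting material charged.

all flasks: starting material 0.40 M; reagent 0.380 M; time 80 min
- west: initiator 12 mM
- east: initiator 20 mM
- north: initiator 25 mM
- south-east: initiator 40 mM
- north-west: initiator 60 mM

    starting material + second chain carrier → by-product + first chain carrier (k1 = 5460 /M/s)
    initiator → 2 initiating radical (k2 = 2.92 × 10⁻⁵ /s)
    2 second chain carrier → ended chains B (k3 = 2 × 10⁶ /M/s)
    reagent + first chain carrier → product + second chain carrier (k4 = 10900 /M/s)
    starting material + initiating radical → capped initiator + first chain carrier (k5 = 1.18 × 10⁵ /M/s)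
    2 first chain carrier → ended chains A (k6 = 1.6 × 10⁷ /M/s)

- a species is counted by the starting material in it: one ended chains A counts as two
- for a step with 2 of a species take k times the square, and two of it per event
- "hardly changes" means that all values lie within two and a half points (for a concentration: within two and a half percent of the largest)
- run time (west): 80 min

* amount of product at the end, in percent of the starting material charged for west, east, north, south-east, north-west, in this order
* how the row runs (falls all the way / rises, then falls / rises all the way / hardly changes / falls, then rises)

How near a flask comes to that ceiling depends on how fast reagent goes. We take both chain carriers at steady state, so the two propagation steps run at one rate. At that rate and at the charge, first chain carrier ends 2.22 times faster than second chain carrier. Since each chain turn takes one reagent and one starting material, the ratio of starting material to reagent rises as reagent falls, and this comparison drifts further the same way. We therefore balance initiation against the ending of first chain carrier and set the ending of second chain carrier aside, although at the charge that is an approximation. This gives an estimated c(first chain carrier) of 1.48 × 10⁻⁷ M in west at the charge. Reagent then decays pseudo-first-order, and its rate constant is the reagent step's constant times that concentration. The time for c(reagent) to halve on these terms is the reagent half-life, 7.16 min in west.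

Now the settings, by hand. Initiator: on these terms, with the rate constants held fixed, the reagent half-life goes as one over the square root of the charge, so north-west has 3.20 min at the charge, shorter than west. Run time: the initiator half-life of 6.6 h is longer than the 80 min run, and 86.9 % of the initiator stands at the end. The reagent half-life in west therefore drifts to 7.68 min. Taking this end value for the whole run, the run holds 10.4 half-lives, and our estimate leaves 0.0733 % of the reagent and puts west at 94.9 %. We expect the flasks with more initiator to lie closer still to the ceiling, and a longer run to take up that remainder.

The forecast gives 94.9 %, 94.99 %, 95 %, 95 % and 95 %, with the row hardly changes, on the ground “Reagent is limiting, capping product”.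

The flasks give 94.9 %, 95.0 %, 95.0 %, 95.0 % and 95.0 %, so the row hardly changes, and in west product still reads 95.0 % after ten times the time. In west the reagent half-life at 80.0 min reads 7.7 min against our 7.68 min, the run is ten times that, and 0.092 % of the reagent is left. In east the same reckoning gives a reagent half-life of 5.95 min and a remainder of 0.00896 %, and the flask holds 0.010 %.

All constants come from no measurement; the run is a simulation.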